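Time in these flasks is best counted in turnovers of X, and what matters is how much G the X meets while it is being lost.

| flask | X | G | D | remark | time |
|---|---|---|---|---|---|
| south-east | 0.40 M | 0.40 M | 0.20 M | run made earlier |  |
| east | 0.40 M | 0.20 M | 0.20 M | run made earlier |  |
| north | 0.40 M | 0.30 M | 0.20 M | run made earlier |  |
| west | 0.80 M | 0.40 M | 0.20 M | run made earlier |  |
| blue | 0.40 M | 0.400 M (in portions, 4, over 1.0 h) | 0.200 M | first portion at the start, last at 1.0 h | 80 min |
| red | 0.40 M | 0.400 M | 0.200 M | everything together at the start | 80 min |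
| amber | 0.40 M | 0.400 M (fed, over 1.0 h) | 0.200 M | all else is in the flask from the start; the feed brings no volume worth counting | 80 min |
| ochre | 0.40 M (fed, over 1.0 h) | 0.400 M | 0.200 M | all else is in the flask from the start; the feed brings no volume worth counting | 80 min |

| run | time / min | E / % | X / % |
|---|---|---|---|
| south-east | 6.00 | 11.0 | 61.4 |
| south-east | 10.0 | 14.1 | 44.7 |
| south-east | 15.0 | 16.8 | 30.6 |
| south-east | 25.0 | 18.3 | 15.8 |
| south-east | 30.0 | 19.7 | 10.3 |
| south-east | 50.0 | 18.7 | 2.5 |
| south-east | 80.0 | 18.5 | 0 |
| east | 4.00 | 3.9 | 74.2 |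
| east | 12.0 | 9.4 | 45.1 |
| east | 25.0 | 11.6 | 19.0 |
| east | 30.0 | 8.9 | 15.6 |
| east | 50.0 | 9.6 | 4.3 |
| east | 60.0 | 9.0 | 4.1 |
| east | 80.0 | 10.3 | 0 |
| north | 12.0 | 11.6 | 41.2 |
| north | 25.0 | 15.4 | 18.5 |
| north | 30.0 | 13.1 | 11.8 |
| north | 50.0 | 14.9 | 3.9 |
| north | 60.0 | 16.2 | 3.3 |
| north | 80.0 | 15.0 | 0 |
| west | 15.0 | 14.6 | 27.4 |
| west | 30.0 | 16.6 | 9.9 |
| west | 50.0 | 14.9 | 4.3 |
| west | 60.0 | 14.9 | 1.9 |
| west | 80.0 | 14.4 | 1.2 |

(standard deviation of a reading: 1 percentage point)

- percentages count the X that a species holds: one J counts as two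
- the numbers in the tables scatter by 1 percentage point (one standard deviation)
- reactions considered so far: X + G -> E; X -> Z; 2 X -> J; G + D -> L; E <-> Q

* which flask leads in amount of E, in percent of the X charged ("all alike" within 1.5 percentage points) (blue / red / amber / ochre / all alike)
* how much E is there at the end, in percent of the X charged: blue
* how much E is there at the end, in percent of the X charged: red
* how much E is there at the end, in percent of the X charged: amber
* how much E is there at the end, in percent of the X charged: ochre

In the south-east run, which has the red recipe, X falls with 0.0744 min⁻¹, so one turnover lasts 13.4 min and the asked time holds 5.95 turnovers. E starts at about 0.0183 min⁻¹ of the charge. That slope meets the final level, a reading of 18.5%, at the knee, 10.1 min.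

E in the south-east run then holds 0.0740 M, less than the 0.200 M of G that D cannot reach. The south-east curve stays level while X, the limiting reagent, reads 2.5% at 50.0 min.

The last levels of the south-east, east and north runs, summed over their G charges, give 0.487 M⁻¹. This is the yield per G charged: the final E, as a share of the X charged, for each unit of G charged at the start. It counts G as charged, not the c_G that X actually meets. My own rough reckoning follows, with an equivalent charge c_G,eq put in place of the G charged.

red: c_G,eq = 0.400 M, E = 19.5%

amber: c_G,eq = feed rate × turnover = 0.0896 M, E = 4.36%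

blue: portions fading by turnovers, c_G,eq = 0.129 M, E = 6.28%

ochre: X arrives evenly, so the midpoint between the G charged and that charge less D, c_G,eq = 0.300 M, E = 14.6%

The forecast says “Red leads”, with blue 7.5%, red 18.7% and amber 5.5%, but it differs from this reckoning on ochre, at 6.5%.

The flasks give 7.78% for blue, 18.9% for red, 6.30% for amber and 15.8% for ochre, so red leads.

    X + G → E (k = 0.0700 M⁻¹ min⁻¹)
    X → Z (k = 0.0500 min⁻¹)
    2 X → J (k = 0.0130 M⁻¹ min⁻¹)
    G + D → L (k = 0.0930 M⁻¹ min⁻¹)
    E ⇌ Q (K = 0.400, k = 0.0290 min⁻¹)

Read backwards, the ochre result equals a charge of 0.324 M of G at this yield. The neighbour of red with 0.80 M of D has more D than G, so no part of the G lies beyond the reach of D. There G falls at about 0.0744 min⁻¹ with D as charged, against 0.0744 min⁻¹ for X as read from the south-east run.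

c_G,eq = 0.200 M, E = 9.73%

That neighbour holds 12.9% of E, more than the reckoned amount, with G at 1.24% of its charge at 80.0 min.

The readings are calculated for substances that don't exist; the scatter is artificial.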